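The readings were generated by integration for substances that don't exist; scatter was added.

A small charge of D, 0.18 M, meets L in several set-ups, and each turnover of L is a single event: it lifts a D to a mono adduct, or it lifts a mono adduct to E.

| setting | south-east | north-west | north | ash | alder | birch | cedar |
|---|---|---|---|---|---|---|---|
| D | 0.18 M | 0.18 M | 0.18 M | 0.18 M | 0.18 M (fed, over 2.40 min) | 0.18 M | 0.18 M |
| L | 1.3 equiv | 0.65 equiv | 0.98 equiv | 1.30 equiv (fed, over 2.40 min) | 1.30 equiv | 1.30 equiv | 1.30 equiv |
| remark | run made earlier | run made earlier | run made earlier | a stirred flask in which L is dosed at a steady rate over 2.40 min without added volume, worked up at 3.0 min | a stirred flask in which D is dosed at a steady rate over 2.40 min without added volume, worked up at 3.0 min | everything together in a closed stirred flask, run for 3.0 min | one stirred flow tank at steady state, fed with the mixture as stated, mean residence time 3.0 min |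
| time |  |  |  | 3.0 min | 3.0 min | 3.0 min |  |

south-east run (percent of the D charged)

| time / min | Q / % | E / % |
|---|---|---|
| 0.250 | 12.6 | 37.7 |
| 0.500 | 11.8 | 38.7 |
| 1.33 | 12.2 | 37.4 |
| 3.00 | 11.3 | 38.8 |

north-west run (percent of the D charged)

| time / s | Q / % | E / % |
|---|---|---|
| 10.0 | 19.8 | 9.7 |
| 20.0 | 19.0 | 8.9 |
| 50.0 | 17.7 | 9.7 |
| 120 | 15.8 | 8.9 |

north run (percent of the D charged)

| time / s | Q / % | E / % |
|---|---|---|
| 25.0 | 19.6 | 21.5 |
| 50.0 | 19.0 | 21.0 |
| 80.0 | 18.1 | 21.1 |
| 120 | 17.1 | 22.1 |

(scatter of a reading: 0.5 percentage points)

- percent here means D units held: one J counts as two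
- the stated concentrations are those of everything mixed, before any reaction; amounts are the same in each set-up
- the feed brings no volume worth counting
- the earlier runs were made in a closed, stirred flask

* the set-up with the highest share of Q in all that became Q or E or J, at the outlet or at the end ("none" if the first two lie within 2 percentage points) (ash / alder / birch / cedar / none)
* share of Q in all that became Q or E or J, at the outlet or at the end, ash
* share of Q in all that became Q or E or J, at the outlet or at the end, alder
* share of Q in all that became Q or E or J, at the outlet or at the end, birch
* share of Q in all that became Q or E or J, at the outlet or at the end, cedar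

In each earlier run E stays flat within the scatter from the first reading on, while Q falls slowly, and in north-west that first reading comes at 10.0 s, a time far shorter than the dosing. Suppose, then, that L, the limiting reagent, has made all its turnovers by the first reading. Counting them, the fraction of D left is one minus the equivalents of L plus E: 0.447 in north-west, 0.235 in north and 0.0770 in south-east. The count also asks for an unseen mono adduct, G, because in south-east Q plus twice E falls short of the L charged by 0.420.

Two amounts now matter, D left and Q standing. Every L meets both, so the level of L cancels from the ratio of its two takes. Q reads nearly the same in north-west and north while Q to D rises from 0.443 to 0.834, so a peak of Q is read between them. Their geometric mean, 0.608, is read as the balance ratio, the Q to D at which L makes Q as fast as it takes Q.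

Birch follows the path of south-east, so my reckoning gives it about 21.4 %, counting J as twice the Q lost. Ash should walk the same path more slowly, with more time for that loss. In alder and cedar, Q to D should stay near or under the balance while little D stands, so Q should stay low there. My order puts birch first.

The forecast chose ash, with 76 %, 45 %, 22 % and 62 % for ash, alder, birch and cedar, holding that “low standing L should favour Q strongly”.

The flask gives birch: ash 14.4 %, alder 6.07 %, birch 22.7 %, cedar 13.6 %.

    L + G → E (k = 0.0800 M⁻¹ s⁻¹)
    L + Q → E (k = 7.80 M⁻¹ s⁻¹)
    D + L → Q (k = 4.80 M⁻¹ s⁻¹)
    D + L → G (k = 4.10 M⁻¹ s⁻¹)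
    D + Q → J (k = 0.0300 M⁻¹ s⁻¹)
    L ⇌ Z (K = 0.240, k = 0.230 s⁻¹)

In alder at 1.50 min, with 18.5 % of the L charge standing, Q to D is 0.570 against the balance of 0.608. The neighbour is alder with 0.780 equiv of L. There the count gives 0.488 of D left, and the flask ends with 48.2 %. Its final Q to D, 0.0581, lies far below the balance, with Q at 2.80 % and a share of 9.10 %.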